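C19H25ClO6 target: convergent route through a radical-built ring C, 28 steps

The retrosynthesis cuts O2–C3 (ring B), C4–C4a (alkyne to enone), C1'=C2' (olefination) and C3''–C4'' (ring C). Within ring A it cuts C5–C6 (Claisen closure) and C7=C8 (metathesis, then dihydroxylation).
The enabling feature lies in ring C (O1''–C2''–C3''–C4''–C5''). The methyl-bearing C3'' neighbours the oxygenated C2'' and stands trans to the bulky C3' carbinol group, and C4'' lies two atoms from O1''. A C4'' radical held on O1'' through an acetal carbon (the later C5'') can therefore close on a vinyl group at C2'', and the vinyl CH2 ends as the methyl group.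
In the forward direction ring C is made first (fragment 1, an enynol) and ring A second (fragment 2, a chloro vinylogous acyl triflate). A Sonogashira coupling joins them, and ring B closes last when C1–OH adds to C3 in 6-endo mode.
C3' and C2'' come from a Sharpless kinetic resolution, and C3'' is set by C2'' in the radical closure. C8a comes from an Evans aldol reaction, and C7 and C8 from OsO4 addition anti to the C8a side chain of a δ-lactone.

Key step: step 5

Remark: locants are those of the target (ring A C4a–C8a, ring B O2/C1/C3/C4, chain C1'–C3', ring C O1''–C5''). Each 1,3-dione is drawn as one tautomer.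

## Fragment 1: enynol 21 (steps 1–12)

Step 1
Reactants: 1 methacrolein; 2 vinylmagnesium bromide
Product: 3 rac-2-methylpenta-1,4-dien-3-ol
Conditions: THF, −78 to 0 °C; then H2O
Reagents that add atoms: none
Why: 1,2-Addition of the vinyl Grignard reagent to the enal carbonyl gives the bis-allylic alcohol as a racemate, which is all the following resolution needs.

Step 2
Reactants: 3 rac-2-methylpenta-1,4-dien-3-ol
Product: 4 (1S)-1-[(2R)-2-methyloxiran-2-yl]prop-2-en-1-ol
Conditions: Ti(OiPr)4 (0.1 equiv), L-(+)-DIPT (0.13 equiv), t-BuOOH (0.45 equiv), 4 Å MS, CH2Cl2, −20 °C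
Reagents that add atoms: tert-butyl hydroperoxide, CC(C)(C)OO
Why: In this Sharpless kinetic resolution the titanium L-(+)-tartrate catalyst should epoxidise only the (S)-alcohol, at its more nucleophilic 1,1-disubstituted alkene and on the face that gives the anti (erythro) epoxy alcohol, so C3' (R) and C2'' (S) are fixed together while the (R)-alcohol and the monosubstituted vinyl group stay behind.

Step 3
Reactants: 4 (1S)-1-[(2R)-2-methyloxiran-2-yl]prop-2-en-1-ol
Product: 5 (2R,3S)-1-(benzyloxy)-2-methylpent-4-ene-2,3-diol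
Conditions: BnOH (3 equiv), NaH (0.2 equiv), THF, 60 °C
Reagents that add atoms: benzyl alcohol, OCc1ccccc1
Why: Base-catalysed SN2 opening of the 2,2-disubstituted epoxide by benzyl oxide takes place at the unhindered CH2 (C2'), so the C3'–O bond and both stereocentres stay untouched, and any epoxide migration to the neighbouring alkoxide is drained through the same terminal epoxide.

Step 4
Reactants: 5 (2R,3S)-1-(benzyloxy)-2-methylpent-4-ene-2,3-diol; 6 ethyl vinyl ether
Product: 7 (2R,3S)-1-(benzyloxy)-3-(2-bromo-1-ethoxyethoxy)-2-methylpent-4-en-2-ol (acetal epimers)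
Conditions: NBS (1.05 equiv), 6 (1.5 equiv), CH2Cl2, −40 to 0 °C
Reagents that add atoms: N-bromosuccinimide, O=C1CCC(=O)N1Br
Why: In this bromoacetalisation (haloetherification of an enol ether) the α-bromo oxocarbenium ion should be captured by the secondary allylic hydroxyl rather than by the crowded tertiary one, and the new acetal centre forms as a mixture that step 7 erases.

Step 5
Reactants: 7 (2R,3S)-1-(benzyloxy)-3-(2-bromo-1-ethoxyethoxy)-2-methylpent-4-en-2-ol
Product: 10 (2R)-1-(benzyloxy)-2-[(2S,3S)-5-ethoxy-3-methyloxolan-2-yl]propan-2-ol (C5'' epimers, CH3 trans to the carbinol group), via C4'' radical 8 (not isolated), via primary radical 9 (not isolated)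
Conditions: Bu3SnH (1.2 equiv, slow addition), AIBN (0.1 equiv), toluene (0.02 M), 80 °C
Reagents that add atoms: none
Why: The stannyl radical abstracts bromine from 7 to give the primary C4'' radical 8, which adds to the inner carbon of the C2'' vinyl group; the exocyclic radical 9 then takes hydrogen from Bu3SnH, so the former =CH2 becomes the C3'' methyl group and the chain is carried on. The closest known reaction type is the Ueno–Stork haloacetal cyclisation of allylic alcohols to 2-alkoxytetrahydrofurans. Ring C closes in 5-exo-trig mode by forming C3''–C4'', and the short C–O bonds of the O1'' tether favour this over 6-endo attack at the terminal carbon. The one new stereocentre, C3'', is controlled by C2'': in the chair-like transition state the bulky C3' carbinol group lies pseudo-equatorial, which places the developing CH2 radical trans to it and gives (3''S). The step needs cyclisation to outrun direct reduction of 8, which the low stationary hydride concentration secures. It also needs chemoselectivity, which is given because only the C–Br bond is reducible: the tertiary OH and the benzyl ether are inert, a hydrogen shift from C2' would lead back to the same product, and the acetal epimers converge later.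

Step 6
Reactants: 10 (2R)-1-(benzyloxy)-2-[(2S,3S)-5-ethoxy-3-methyloxolan-2-yl]propan-2-ol
Product: 12 tert-butyldimethylsilyl ether of 10 at C3'–O, via potassium alkoxide 11 (not isolated)
Conditions: KH, 18-crown-6 (cat.), THF, 0 °C; then TBSCl, 0 °C to rt
Reagents that add atoms: tert-butyldimethylsilyl chloride, CC(C)(C)[Si](C)(C)Cl; potassium hydride, [K+].[H-] (potassium only in 11)
Why: O-Silylation of the preformed alkoxide covers the hindered tertiary alcohol under basic conditions that cannot ionise the mixed acetal, and the cover is needed because a free C3'–OH could capture the oxocarbenium ion of step 7.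

Step 7
Reactants: 12 tert-butyldimethylsilyl ether of 10
Product: 13 tert-butyl{[(2R)-1-(benzyloxy)-2-[(2S,3S)-3-methyloxolan-2-yl]propan-2-yl]oxy}dimethylsilane
Conditions: Et3SiH, BF3·OEt2, CH2Cl2, −78 °C
Reagents that add atoms: none
Why: In this ionic reduction of a cyclic acetal the Lewis acid expels ethoxide and the five-membered oxocarbenium ion takes hydride from the silane, which turns C5'' into CH2 and removes the epimeric centre while the silyl and benzyl ethers persist in the cold.

Step 8
Reactants: 13 tert-butyl{[(2R)-1-(benzyloxy)-2-[(2S,3S)-3-methyloxolan-2-yl]propan-2-yl]oxy}dimethylsilane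
Product: 14 (2R)-2-(tert-butyldimethylsilyloxy)-2-[(2S,3S)-3-methyloxolan-2-yl]propan-1-ol
Conditions: H2 (1 atm), Pd/C, EtOAc, rt
Reagents that add atoms: none
Why: Hydrogenolysis of the benzyl ether is clean here because the molecule holds no alkene at this stage and the silyl ether and ring C are inert to it.

Step 9
Reactants: 14 (2R)-2-(tert-butyldimethylsilyloxy)-2-[(2S,3S)-3-methyloxolan-2-yl]propan-1-ol
Product: 15 (2S)-2-(tert-butyldimethylsilyloxy)-2-[(2S,3S)-3-methyloxolan-2-yl]propanal
Conditions: Dess–Martin periodinane, CH2Cl2, 0 °C to rt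
Reagents that add atoms: none
Why: Dess–Martin oxidation of the primary alcohol gives an aldehyde whose α-carbon (C3') is fully substituted, so it can neither enolise nor epimerise (the descriptor changes only through the priority rules).

Step 10
Reactants: 16 3-bromo-1-(trimethylsilyl)prop-1-yne; 17 triethyl phosphite
Product: 18 diethyl [3-(trimethylsilyl)prop-2-yn-1-yl]phosphonate
Conditions: neat, 130 °C
Reagents that add atoms: none
Why: The Michaelis–Arbuzov reaction of a primary propargylic bromide with the phosphite delivers the olefination reagent with loss of bromoethane.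

Step 11
Reactants: 15 (2S)-2-(tert-butyldimethylsilyloxy)-2-[(2S,3S)-3-methyloxolan-2-yl]propanal; 18 diethyl [3-(trimethylsilyl)prop-2-yn-1-yl]phosphonate
Product: 20 (3E,5R)-5-(tert-butyldimethylsilyloxy)-5-[(2S,3S)-3-methyloxolan-2-yl]-1-(trimethylsilyl)hex-3-en-1-yne, via lithiated phosphonate 19 (not isolated)
Conditions: 18, LiN(SiMe3)2, THF, −78 °C; then 15, −78 °C to rt
Reagents that add atoms: lithium bis(trimethylsilyl)amide, [Li+].C[Si](C)(C)[N-][Si](C)(C)C (lithium only in 19)
Why: The Horner–Wadsworth–Emmons reaction of the alkynyl-stabilised phosphonate anion with the α-branched aldehyde forms C1'=C2' with the E geometry typical of this reagent, which the bulk at C3' reinforces.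

Step 12
Reactants: 20 (3E,5R)-5-(tert-butyldimethylsilyloxy)-5-[(2S,3S)-3-methyloxolan-2-yl]-1-(trimethylsilyl)hex-3-en-1-yne
Product: 21 (2R,3E)-2-[(2S,3S)-3-methyloxolan-2-yl]hex-3-en-5-yn-2-ol
Conditions: Bu4NF (3 equiv), THF, rt to 45 °C
Reagents that add atoms: none
Why: Fluoride cleaves the C–Si bond of the alkyne and the O–Si bond of the tertiary ether in one operation, so no protecting group of fragment 1 has to be removed after the union.

## Fragment 2: triflate 42 (steps 13–26)

Step 13
Reactants: 22 (S)-4-benzyl-1,3-oxazolidin-2-one; 23 (E)-but-2-enoyl chloride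
Product: 25 (4S)-4-benzyl-3-[(2E)-but-2-enoyl]-1,3-oxazolidin-2-one, via lithium oxazolidinide 24 (not isolated)
Conditions: n-BuLi, THF, −78 °C; then 23, −78 to 0 °C
Reagents that add atoms: n-butyllithium, [Li]CCCC (lithium only in 24)
Why: N-Acylation of the lithiated auxiliary with the acid chloride is the standard entry to the crotonate imide.

Step 14
Reactants: 25 (4S)-4-benzyl-3-[(2E)-but-2-enoyl]-1,3-oxazolidin-2-one; 26 acetaldehyde
Product: 28 (4S)-4-benzyl-3-[(2S,3R)-2-ethenyl-3-hydroxybutanoyl]-1,3-oxazolidin-2-one, via boron dienolate 27 (not isolated)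
Conditions: Bu2BOTf, Et3N, CH2Cl2, −78 to 0 °C; then 26, −78 °C; then pH 7 buffer, MeOH, H2O2
Reagents that add atoms: dibutylboron triflate, CCCCB(CCCC)OS(=O)(=O)C(F)(F)F (boron only in 27)
Why: In this Evans syn aldol reaction of a crotonate imide the Z boron dienolate reacts at its α-carbon through a chair transition state on the face away from the benzyl group, which sets C8a with the target configuration and a vinyl group (the later C8), while the carbinol centre (C4a) is oxidised away in step 22.

Step 15
Reactants: 28 (4S)-4-benzyl-3-[(2S,3R)-2-ethenyl-3-hydroxybutanoyl]-1,3-oxazolidin-2-one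
Product: 29 (4S)-4-benzyl-3-[(2S,3R)-3-(tert-butyldimethylsilyloxy)-2-ethenylbutanoyl]-1,3-oxazolidin-2-one
Conditions: TBSOTf, 2,6-lutidine, CH2Cl2, 0 °C
Reagents that add atoms: tert-butyldimethylsilyl triflate, CC(C)(C)[Si](C)(C)OS(=O)(=O)C(F)(F)F
Why: Silylation of the secondary alcohol masks the future C4a ketone, which could not coexist with the allylic C8a–H of the next intermediates.

Step 16
Reactants: 29 (4S)-4-benzyl-3-[(2S,3R)-3-(tert-butyldimethylsilyloxy)-2-ethenylbutanoyl]-1,3-oxazolidin-2-one
Product: 30 (2R,3R)-3-(tert-butyldimethylsilyloxy)-2-ethenylbutan-1-ol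
Conditions: LiBH4, Et2O–THF, 0 °C
Reagents that add atoms: none
Why: Reductive removal of the auxiliary turns the acyl carbon directly into C1H2OH without enolisation at C8a (the descriptor changes only through the priority rules).

Step 17
Reactants: 30 (2R,3R)-3-(tert-butyldimethylsilyloxy)-2-ethenylbutan-1-ol; 31 methacryloyl chloride
Product: 32 (2R,3R)-3-(tert-butyldimethylsilyloxy)-2-ethenylbutyl 2-methylprop-2-enoate
Conditions: Et3N, DMAP (cat.), CH2Cl2, 0 °C
Reagents that add atoms: none
Why: Esterification of the primary alcohol brings in C6, C7 and the C7 methyl group and ties them to C1–O for the ring closure.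

Step 18
Reactants: 32 (2R,3R)-3-(tert-butyldimethylsilyloxy)-2-ethenylbutyl 2-methylprop-2-enoate
Product: 33 (5R)-5-[(1R)-1-(tert-butyldimethylsilyloxy)ethyl]-3-methyl-5,6-dihydro-2H-pyran-2-one
Conditions: second-generation Grubbs catalyst (5 mol %), CH2Cl2 (0.005 M), reflux
Reagents that add atoms: none
Why: Ring-closing metathesis of the vinyl group with the methacrylate forms the trisubstituted C7=C8 bond inside a six-membered lactone, a pattern that this ruthenium carbene reaches routinely with loss of ethene.

Step 19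
Reactants: 33 (5R)-5-[(1R)-1-(tert-butyldimethylsilyloxy)ethyl]-3-methyl-5,6-dihydro-2H-pyran-2-one
Product: 34 (3R,4R,5S)-5-[(1R)-1-(tert-butyldimethylsilyloxy)ethyl]-3,4-dihydroxy-3-methyloxan-2-one (cis-diol, trans to the C8a side chain)
Conditions: OsO4 (5 mol %), NMO (2 equiv), acetone–H2O, rt
Reagents that add atoms: N-methylmorpholine N-oxide, C[N+]1([O-])CCOCC1; water, O
Why: In this Upjohn dihydroxylation OsO4 adds suprafacially to C7=C8 from the face opposite to the bulky allylic side chain on C8a, which sets C7 (R) and C8 (R) and, once C1 is counted as the substituent of ring A, places O7, O8 and C1 on one face as in the target.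

Step 20
Reactants: 34 (3R,4R,5S)-5-[(1R)-1-(tert-butyldimethylsilyloxy)ethyl]-3,4-dihydroxy-3-methyloxan-2-one
Product: 35 3,4-O-isopropylidene derivative (acetonide) of 34
Conditions: 2,2-dimethoxypropane, PPTS (cat.), CH2Cl2, rt
Reagents that add atoms: 2,2-dimethoxypropane, COC(C)(C)OC
Why: Ketalisation of the cis-1,2-diol gives a base-stable, non-migrating protecting group that also bends the lactone toward the boat needed in step 23.

Step 21
Reactants: 35 acetonide of 34
Product: 36 (3R,4R)-5-[(1R)-1-hydroxyethyl]-3,4-(isopropylidenedioxy)-3-methyloxan-2-one (C8a unchanged)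
Conditions: HF·pyridine, pyridine, THF, 0 °C to rt
Reagents that add atoms: none
Why: Buffered fluoride desilylation frees the secondary alcohol without the alkoxide that would invite translactonisation and without harm to the acetonide.

Step 22
Reactants: 36 (3R,4R)-5-[(1R)-1-hydroxyethyl]-3,4-(isopropylidenedioxy)-3-methyloxan-2-one
Product: 37 (3R,4R,5S)-5-acetyl-3,4-(isopropylidenedioxy)-3-methyloxan-2-one
Conditions: Dess–Martin periodinane, CH2Cl2, 0 °C to rt; used crude
Reagents that add atoms: none
Why: The neutral Dess–Martin oxidation gives the methyl ketone (C4a, C5) under conditions too mild to enolise the β-acyloxy ketone at C8a.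

Step 23
Reactants: 37 (3R,4R,5S)-5-acetyl-3,4-(isopropylidenedioxy)-3-methyloxan-2-one
Product: 39 (4R,5R,6S)-6-(hydroxymethyl)-4,5-(isopropylidenedioxy)-4-methylcyclohexane-1,3-dione, via lithium enolate 38 (not isolated)
Conditions: LiN(SiMe3)2 (2.3 equiv), THF, −78 to 0 °C; then AcOH
Reagents that add atoms: lithium bis(trimethylsilyl)amide, [Li+].C[Si](C)(C)[N-][Si](C)(C)C (lithium only in 38)
Why: In this intramolecular Claisen (Dieckmann-type) condensation, kinetic deprotonation at the methyl group gives an enolate whose carbon (C5) attacks the lactone carbonyl (C6) across the boat that the cis-fused acetonide imposes, the C1 alkoxide is expelled, and irreversible deprotonation of the 1,3-dione drives the closure of ring A without touching C7, C8 or C8a.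

Step 24
Reactants: 39 (4R,5R,6S)-6-(hydroxymethyl)-4,5-(isopropylidenedioxy)-4-methylcyclohexane-1,3-dione
Product: 40 2-chloro derivative of 39 (Cl on C5, drawn as the C4a enol)
Conditions: NCS (1.0 equiv), CH2Cl2, 0 °C
Reagents that add atoms: N-chlorosuccinimide, O=C1CCC(=O)N1Cl
Why: Electrophilic chlorination of a cyclic 1,3-dione takes place at the enolic carbon between the carbonyl groups (C5), and one equivalent of reagent leaves the primary alcohol and the acetonide alone.

Step 25
Reactants: 40 2-chloro derivative of 39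
Product: 41 (7R,8R,8aS)-configured C4a enol triflate: 2-chloro-6-(hydroxymethyl)-4,5-(isopropylidenedioxy)-4-methyl-3-oxocyclohex-1-en-1-yl trifluoromethanesulfonate
Conditions: PhNTf2 (1.1 equiv), Et3N (1.5 equiv), CH2Cl2, 0 °C to rt
Reagents that add atoms: N-phenylbis(trifluoromethanesulfonimide), O=S(=O)(N(c1ccccc1)S(=O)(=O)C(F)(F)F)C(F)(F)F
Why: O-Sulfonylation of the ammonium enolate with the mild triflimide reagent, which leaves aliphatic alcohols alone, should take place at the oxygen on C4a because the other oxygen is screened by the fully substituted C7, as is the rule for 4,4-disubstituted cyclohexane-1,3-diones.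

Step 26
Reactants: 41 C4a enol triflate
Product: 42 (7R,8R,8aS)-configured triol: 2-chloro-4,5-dihydroxy-6-(hydroxymethyl)-4-methyl-3-oxocyclohex-1-en-1-yl trifluoromethanesulfonate
Conditions: CF3CO2H–H2O (9:1), 0 °C
Reagents that add atoms: none
Why: Acid hydrolysis of the isopropylidene ketal is placed here, on the robust fragment, because vinyl triflate, vinyl chloride and ketone tolerate cold aqueous acid whereas the tertiary allylic alcohol that arrives in step 27 might not.

## Union and ring B (steps 27–28)

Step 27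
Reactants: 42 triol triflate; 21 (2R,3E)-2-[(2S,3S)-3-methyloxolan-2-yl]hex-3-en-5-yn-2-ol
Product: 43 (7R,8R,8aS,3'R,2''S,3''S)-enynone: 2-chloro-5,6-dihydroxy-4-(hydroxymethyl)-6-methylcyclohex-2-en-1-one that carries the (3E)-5-hydroxy-5-[3-methyloxolan-2-yl]hex-3-en-1-ynyl group on C3 (target C4a)
Conditions: Pd(PPh3)4 (5 mol %), CuI (10 mol %), Et3N, THF, rt, degassed
Reagents that add atoms: none
Why: In this Sonogashira coupling zerovalent palladium inserts into the activated C4a–OTf bond of the vinylogous acyl triflate far faster than into the C5–Cl bond, the copper acetylide of 21 is transferred to form C4–C4a, and the free hydroxyl groups and the E alkene are spectators under tertiary-amine conditions.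

Step 28
Reactants: 43 enynone
Product: 44 CNP0432723.2 (7R,8R,8aS,3'R,2''S,3''S)
Conditions: AgOTf (5 mol %), acetone, 0 °C to rt, dark
Reagents that add atoms: none
Why: In this silver-catalysed cycloisomerisation of an alkynol (an intramolecular 1,6-oxa-Michael addition) C1–OH attacks C3, the alkyne carbon at the positive end of the enynone dipole, in 6-endo-dig mode, and protodemetalation at C4 leaves the dienol ether of ring B without touching any stereocentre.

## Compound list

1 | methacrolein | C=C(C)C=O | starting material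
2 | vinylmagnesium bromide | C=C[Mg]Br | starting material
3 | rac-2-methylpenta-1,4-dien-3-ol | C=CC(O)C(C)=C | intermediate
4 | (1S)-1-[(2R)-2-methyloxiran-2-yl]prop-2-en-1-ol | C=C[C@H](O)[C@@]1(C)CO1 | intermediate
5 | (2R,3S)-1-(benzyloxy)-2-methylpent-4-ene-2,3-diol | C=C[C@H](O)[C@](C)(O)COCc1ccccc1 | intermediate
6 | ethyl vinyl ether | C=COCC | starting material
7 | (2R,3S)-1-(benzyloxy)-3-(2-bromo-1-ethoxyethoxy)-2-methylpent-4-en-2-ol (acetal epimers) | C=C[C@H](OC(OCC)CBr)[C@](C)(O)COCc1ccccc1 | intermediate
8 | C4'' radical from 7 (not isolated) | [CH2]C(OCC)O[C@@H](C=C)[C@](C)(O)COCc1ccccc1 | intermediate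
9 | cyclised primary radical (not isolated) | [CH2][C@H]1CC(OCC)O[C@@H]1[C@](C)(O)COCc1ccccc1 | intermediate
10 | (2R)-1-(benzyloxy)-2-[(2S,3S)-5-ethoxy-3-methyloxolan-2-yl]propan-2-ol (C5'' epimers) | C[C@H]1CC(OCC)O[C@@H]1[C@](C)(O)COCc1ccccc1 | intermediate
11 | potassium alkoxide of 10 (not isolated) | C[C@H]1CC(OCC)O[C@@H]1[C@](C)([O-])COCc1ccccc1.[K+] | intermediate
12 | tert-butyldimethylsilyl ether of 10 | C[C@H]1CC(OCC)O[C@@H]1[C@](C)(O[Si](C)(C)C(C)(C)C)COCc1ccccc1 | intermediate
13 | tert-butyl{[(2R)-1-(benzyloxy)-2-[(2S,3S)-3-methyloxolan-2-yl]propan-2-yl]oxy}dimethylsilane | C[C@H]1CCO[C@@H]1[C@](C)(O[Si](C)(C)C(C)(C)C)COCc1ccccc1 | intermediate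
14 | (2R)-2-(tert-butyldimethylsilyloxy)-2-[(2S,3S)-3-methyloxolan-2-yl]propan-1-ol | C[C@H]1CCO[C@@H]1[C@](C)(O[Si](C)(C)C(C)(C)C)CO | intermediate
15 | (2S)-2-(tert-butyldimethylsilyloxy)-2-[(2S,3S)-3-methyloxolan-2-yl]propanal | C[C@H]1CCO[C@@H]1[C@](C)(O[Si](C)(C)C(C)(C)C)C=O | intermediate
16 | 3-bromo-1-(trimethylsilyl)prop-1-yne | C[Si](C)(C)C#CCBr | starting material
17 | triethyl phosphite | CCOP(OCC)OCC | starting material
18 | diethyl [3-(trimethylsilyl)prop-2-yn-1-yl]phosphonate | CCOP(=O)(CC#C[Si](C)(C)C)OCC | intermediate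
19 | lithiated phosphonate from 18 (not isolated) | [Li+].CCOP(=O)(OCC)[CH-]C#C[Si](C)(C)C | intermediate
20 | (3E,5R)-5-(tert-butyldimethylsilyloxy)-5-[(2S,3S)-3-methyloxolan-2-yl]-1-(trimethylsilyl)hex-3-en-1-yne | C[C@H]1CCO[C@@H]1[C@](C)(O[Si](C)(C)C(C)(C)C)/C=C/C#C[Si](C)(C)C | intermediate
21 | (2R,3E)-2-[(2S,3S)-3-methyloxolan-2-yl]hex-3-en-5-yn-2-ol | C[C@H]1CCO[C@@H]1[C@](C)(O)/C=C/C#C | intermediate
22 | (S)-4-benzyl-1,3-oxazolidin-2-one | O=C1N[C@@H](Cc2ccccc2)CO1 | starting material
23 | (E)-but-2-enoyl chloride | C/C=C/C(=O)Cl | starting material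
24 | lithium salt of 22 (not isolated) | [Li+].O=C1[N-][C@@H](Cc2ccccc2)CO1 | intermediate
25 | (4S)-4-benzyl-3-[(2E)-but-2-enoyl]-1,3-oxazolidin-2-one | C/C=C/C(=O)N1[C@@H](Cc2ccccc2)COC1=O | intermediate
26 | acetaldehyde | CC=O | starting material
27 | Z dibutylboron dienolate of 25 (not isolated) | C=C/C=C(\OB(CCCC)CCCC)N1[C@@H](Cc2ccccc2)COC1=O | intermediate
28 | (4S)-4-benzyl-3-[(2S,3R)-2-ethenyl-3-hydroxybutanoyl]-1,3-oxazolidin-2-one | C[C@@H](O)[C@H](C=C)C(=O)N1[C@@H](Cc2ccccc2)COC1=O | intermediate
29 | (4S)-4-benzyl-3-[(2S,3R)-3-(tert-butyldimethylsilyloxy)-2-ethenylbutanoyl]-1,3-oxazolidin-2-one | C[C@@H](O[Si](C)(C)C(C)(C)C)[C@H](C=C)C(=O)N1[C@@H](Cc2ccccc2)COC1=O | intermediate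
30 | (2R,3R)-3-(tert-butyldimethylsilyloxy)-2-ethenylbutan-1-ol | C[C@@H](O[Si](C)(C)C(C)(C)C)[C@H](C=C)CO | intermediate
31 | methacryloyl chloride | C=C(C)C(=O)Cl | starting material
32 | (2R,3R)-3-(tert-butyldimethylsilyloxy)-2-ethenylbutyl 2-methylprop-2-enoate | C[C@@H](O[Si](C)(C)C(C)(C)C)[C@H](C=C)COC(=O)C(C)=C | intermediate
33 | (5R)-5-[(1R)-1-(tert-butyldimethylsilyloxy)ethyl]-3-methyl-5,6-dihydro-2H-pyran-2-one | C[C@@H](O[Si](C)(C)C(C)(C)C)[C@@H]1C=C(C)C(=O)OC1 | intermediate
34 | (3R,4R,5S)-5-[(1R)-1-(tert-butyldimethylsilyloxy)ethyl]-3,4-dihydroxy-3-methyloxan-2-one | C[C@@H](O[Si](C)(C)C(C)(C)C)[C@@H]1[C@@H](O)[C@@](C)(O)C(=O)OC1 | intermediate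
35 | acetonide of 34 | C[C@@H](O[Si](C)(C)C(C)(C)C)[C@@H]1[C@H]2OC(C)(C)O[C@@]2(C)C(=O)OC1 | intermediate
36 | hydroxyethyl lactone acetonide | C[C@@H](O)[C@@H]1[C@H]2OC(C)(C)O[C@@]2(C)C(=O)OC1 | intermediate
37 | (3R,4R,5S)-5-acetyl-3,4-(isopropylidenedioxy)-3-methyloxan-2-one | CC(=O)[C@@H]1[C@H]2OC(C)(C)O[C@@]2(C)C(=O)OC1 | intermediate
38 | lithium enolate of 37 (not isolated) | [Li+].C=C([O-])[C@@H]1[C@H]2OC(C)(C)O[C@@]2(C)C(=O)OC1 | intermediate
39 | (4R,5R,6S)-6-(hydroxymethyl)-4,5-(isopropylidenedioxy)-4-methylcyclohexane-1,3-dione | OC[C@@H]1C(=O)CC(=O)[C@]2(C)OC(C)(C)O[C@H]12 | intermediate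
40 | 2-chloro derivative of 39 (C4a enol form) | OC[C@@H]1C(O)=C(Cl)C(=O)[C@]2(C)OC(C)(C)O[C@H]12 | intermediate
41 | C4a enol triflate, acetonide | OC[C@@H]1C(OS(=O)(=O)C(F)(F)F)=C(Cl)C(=O)[C@]2(C)OC(C)(C)O[C@H]12 | intermediate
42 | C4a enol triflate, free triol | OC[C@@H]1C(OS(=O)(=O)C(F)(F)F)=C(Cl)C(=O)[C@](C)(O)[C@@H]1O | intermediate
43 | enynone tetraol | C[C@H]1CCO[C@@H]1[C@](C)(O)/C=C/C#CC1=C(Cl)C(=O)[C@](C)(O)[C@H](O)[C@@H]1CO | intermediate
44 | CNP0432723.2 | C[C@H]1CCO[C@@H]1[C@](C)(O)/C=C/C1=CC2=C(Cl)C(=O)[C@](C)(O)[C@H](O)[C@@H]2CO1 | target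

## Step count and weak points

Total step count: 28 (12 for fragment 1 including the phosphonate, 14 for fragment 2, 2 after the union).
Longest linear sequence: 16 steps (22 to 44, steps 13–28).

**Step 25.** The two enolate oxygens may be poorly discriminated during sulfonylation, and the weakly nucleophilic chloro enolate may react slowly.
Fallback, from 40 back to 43: the primary alcohol of 40 is silylated (TBSCl, imidazole) to the silyl ether F1. Ph3PBr2 and Et3N then exchange an enol oxygen for bromine. In this deoxygenative halogenation bromide has to add to the carbon that loses its oxygen, so the neopentyl C6 is passed over and the β-bromo enone F2 should result. Cold aqueous CF3CO2H removes the silyl ether and the acetonide to give the bromo triol F3, which takes the place of 42 in the Sonogashira coupling and rejoins the route at 43.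

**Step 23.** A proton may move from C8a to the kinetic enolate, followed by β-elimination of the lactone carboxylate, or the closure may be slow because it must pass through a bridged boat.
Fallback, from 35 back to 39:
- The lactone of 35 is opened with MeNH(OMe)·HCl and iPrMgCl to the hydroxy Weinreb amide F4.
- The primary alcohol is benzylated under neutral conditions (2-benzyloxy-1-methylpyridinium triflate, MgO) to the benzyl ether F5.
- Bu4NF frees the secondary alcohol F6, and Dess–Martin oxidation gives the methyl ketone F7, in which the β-leaving group is now a poor one and the chain is open.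
- LiN(SiMe3)2 closes ring A on the amide carbonyl through an ordinary chair to the benzyl-protected dione F8.
- Hydrogenolysis over Pd/C returns 39.

**Step 28.** Attack at C4 (5-exo closure) may compete, or silver or trace acid may ionise the tertiary allylic alcohol.
Fallback, from 43 back to 44: diethylamine is added to 43 in 1,6-fashion at C3 to give the push–pull dienaminone F9. On gentle warming with acetic acid, C1–OH displaces the amine at C3 by addition–elimination (6-exo-trig), which closes ring B without a metal and gives 44.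

Further compounds
F1 | step 25 | C1–O-tert-butyldimethylsilyl ether of 40 | CC(C)(C)[Si](C)(C)OC[C@@H]1C(O)=C(Cl)C(=O)[C@]2(C)OC(C)(C)O[C@H]12
F2 | step 25 | C4a-bromo C5-chloro enone, silyl ether and acetonide | CC(C)(C)[Si](C)(C)OC[C@@H]1C(Br)=C(Cl)C(=O)[C@]2(C)OC(C)(C)O[C@H]12
F3 | step 25 | C4a-bromo C5-chloro enone, free triol | OC[C@@H]1C(Br)=C(Cl)C(=O)[C@](C)(O)[C@@H]1O
F4 | step 23 | hydroxy Weinreb amide from 35 | CON(C)C(=O)[C@]1(C)OC(C)(C)O[C@@H]1[C@H](CO)[C@@H](C)O[Si](C)(C)C(C)(C)C
F5 | step 23 | C1–O-benzyl ether of F4 | CON(C)C(=O)[C@]1(C)OC(C)(C)O[C@@H]1[C@H](COCc2ccccc2)[C@@H](C)O[Si](C)(C)C(C)(C)C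
F6 | step 23 | secondary alcohol from F5 | CON(C)C(=O)[C@]1(C)OC(C)(C)O[C@@H]1[C@H](COCc2ccccc2)[C@@H](C)O
F7 | step 23 | methyl ketone from F6 | CON(C)C(=O)[C@]1(C)OC(C)(C)O[C@@H]1[C@H](COCc2ccccc2)C(C)=O
F8 | step 23 | C1–O-benzyl ether of 39 | C(OC[C@@H]1C(=O)CC(=O)[C@]2(C)OC(C)(C)O[C@H]12)c1ccccc1
F9 | step 28 | C3-diethylamino dienone from 43 | C[C@H]1CCO[C@@H]1[C@](C)(O)/C=C/C(N(CC)CC)=CC1=C(Cl)C(=O)[C@](C)(O)[C@H](O)[C@@H]1CO
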